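Temperature separates south-east, south, south-west and north-west: these flasks share one charge and differ in how hot they are held.

the same everywhere: left-handed substrate 0.10 M; right-handed substrate 0.10 M
- maple: reagent 0.040 M; catalyst 0.10 mM; temperature 50 °C; run made earlier
- ash: reagent 0.16 M; catalyst 0.10 mM; temperature 83 °C; run made earlier
- elm: reagent 0.080 M; catalyst 0.15 mM; temperature 50 °C; run made earlier
- south-east: reagent 0.0800 M; catalyst 0.10 mM; at 95 °C until 20 h, from then on at 35 °C; time 4.0 d
- south: reagent 0.0800 M; catalyst 0.10 mM; temperature 95 °C; time 4.0 d
- south-west: reagent 0.0800 M; catalyst 0.10 mM; temperature 65 °C; time 4.0 d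
- north-west: reagent 0.0800 M; catalyst 0.10 mM; temperature 35 °C; time 4.0 d

| run | time / d | left-handed product / % | left-handed substrate / % |
|---|---|---|---|
| maple | 5.00 | 15.8 | 34.3 |
| maple | 8.00 | 17.3 | 31.3 |
| maple | 12.0 | 16.5 | 34.6 |
| maple | 15.0 | 16.2 | 32.2 |
| maple | 25.0 | 18.6 | 35.6 |
| maple | 30.0 | 14.9 | 34.6 |
| ash | 0.417 | 26.3 | 24.4 |
| ash | 0.833 | 25.7 | 23.1 |
| ash | 1.04 | 26.5 | 25.5 |
| ash | 1.67 | 28.4 | 22.2 |
| ash | 2.50 | 25.3 | 23.6 |
| ash | 4.00 | 27.2 | 22.2 |
| ash | 5.00 | 26.7 | 24.2 |
| elm | 6.00 | 30.3 | 20.0 |
| elm | 12.0 | 29.4 | 19.8 |
| elm | 20.0 | 29.0 | 20.5 |
| elm | 25.0 | 30.8 | 23.0 |
| elm | 30.0 | 30.4 | 23.0 |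

(readings scatter by 1 percentage point)

- catalyst is single-handed; left-handed substrate and right-handed substrate are mirror images of each other, charged as a racemate, each of them at the stated concentration
- what may be going on: reagent + catalyst + left-handed substrate -> catalyst + left-handed product; reagent + catalyst + right-handed substrate -> catalyst + right-handed product; reagent <-> dormant form; 2 reagent -> self-condensation product

1. the flask that comes out highest in amount of left-handed product, in percent of the left-handed substrate and right-handed substrate together charged, or "all alike" when all lie within 1.5 percentage points (south-east / south / south-west / north-west / all alike)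
2. left-handed product at the end, in percent of the left-handed substrate and right-handed substrate together charged, south-east
3. left-handed product at the end, in percent of the left-handed substrate and right-handed substrate together charged, south
4. left-handed product at the end, in percent of the left-handed substrate and right-handed substrate together charged, south-west
5. left-handed product at the end, in percent of the left-handed substrate and right-handed substrate together charged, north-west

Each earlier run is flat from its first reading, so you get end yields and no rates, and the reckoning has to work from end yields. Reagent is the limiting reagent, at 0.0800 M against 0.10 M of left-handed substrate, and I follow two of the ways it can go: to left-handed product and to self-condensation product. Catalysis takes reagent at a rate proportional to [reagent], pseudo-first-order while [catalyst] and the substrate hold roughly steady, and self-condensation takes it at a rate proportional to [reagent] squared. Call a the [reagent] at which the two use reagent equally fast. At any moment the share going to product is a/(a + [reagent]), so the early, concentrated reagent is the most wasted. Adding this up as [reagent] falls gives [left-handed product] = a ln(1 + starting [reagent]/a). Left-handed substrate does fall in the earlier runs, so a is an effective mean for a given catalyst charge.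

Maple averages 0.0331 M of left-handed product from 0.040 M of reagent, and the rule returns that for a = 0.0893 M at 50 °C. Ash averages 0.0532 M from 0.16 M, which reads as a = 0.0280 M at 83 °C. So a is smaller in the hotter run, and both values carry the scatter of the readings. I assume the same factor for each degree. Then in south, at 95 °C, the crossover concentration, the [reagent] at which catalysis and self-condensation use reagent equally fast, is 0.0184 M, and the rule gives 15.4%. Ash was flat by 0.417 d, earlier than the 20 h at which south-east is cooled. South-east is also hotter than ash, though it has half the reagent, so I give it the same figure as south. South-west gets a = 0.0527 M and 24.3%. North-west gets a = 0.151 M and 32.1%, the highest, but that figure is for a finished flask, and the earlier runs were held at 50 °C and 83 °C, warmer than the 35 °C of north-west.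

The forecast names north-west as highest, with 14.5% for south-east, of which it says “so it matches south”, 14.3% for south, 24% for south-west and 28% for north-west, and its north-west stands below mine.

The flasks give 16.0% in south-east, 16.0% in south, 23.9% in south-west and 28.2% in north-west, so north-west comes out highest.

    reagent + catalyst + left-handed substrate → catalyst + left-handed product (k = 7.47 /M²/s, Ea = 39.0 kJ/mol)
    reagent + catalyst + right-handed substrate → catalyst + right-handed product (k = 0.290 /M²/s, Ea = 36.0 kJ/mol)
    reagent ⇌ dormant form (K = 3.44, k = 6.57 × 10⁻⁶ /s, Ea = 100 kJ/mol, ΔH = −24.0 kJ/mol)
    2 reagent → self-condensation product (k = 2.31 × 10⁻⁴ /M/s, Ea = 77.0 kJ/mol)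
    (constants at 35 °C)

Against my 15.4%, south gave 16.0%. Now take the neighbour of south-east charged with 0.020 M of reagent, the other charges and the time held. The same crossover of 0.0184 M gives 6.77%, and the flask gives 6.96%. The reagent of the neighbour stands at 0% at the end, and 69.6% of the reagent charged became left-handed product, against 40.0% in south-east.

The data stem from a simulated flask on assumed constants, and the scatter is random.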